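**Retrosynthetic overview**
- Endgame: the α-methylene lactone is unmasked last from a Me2NCH2 Mannich adduct; before that, the C8 methacrylate and then the C9 acetate are put on an 8,9-cis-diol.
- Key (bold) step: C8–C9 is the ring-closing bond. RCM of a C7-vinyl/C10-vinyl diene gives a strained Z-C8=C9 alkene on the already bridged furanone, and one osmylation then sets both C8 and C9 under control of the bicycle.
- Furanone: gold-catalysed 5-endo cyclisation of a C10-hydroxy ynone, assembled by Sonogashira coupling (C3–C4) of a Z-vinyl iodide lactone with an alkynyl carbinol.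
- Lactone (C6, C7, C11) from (S)-5-(hydroxymethyl)butenolide by anti vinyl conjugate addition/Mannich trapping, then Z-selective iodo-olefination (C4=C5); C10 from Pd-catalysed asymmetric opening of isoprene monoepoxide.
- Ring order: lactone, then furanone, then the ten-membered carbocycle.

Numbering: macrocycles carry germacranolide numbers (C1 ketone, C2=C3, C3–O–C10 ether bridge, C4(Me-15)=C5, C6 lactone O, C7, C8, C9, C10(Me-14), C11–C12(=O)–C13); "β" is the face of the ether bridge and of C11.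

Assumption: in step 6 the Trost ligand antipode that gives the (S)-ether 9 is used (written as R,R; the sense is confirmed by Mosher analysis on the first run).

**Step 1**
Reactants: 1 (S)-5-(hydroxymethyl)furan-2(5H)-one
Product: 2 (S)-5-{[tert-butyl(diphenyl)silyl]oxymethyl}furan-2(5H)-one
Conditions: TBDPSCl, imidazole, CH2Cl2, 0 °C to rt
Reagents that add atoms: tert-butyl(chloro)diphenylsilane (CC(C)(C)[Si](Cl)(c1ccccc1)c1ccccc1)
Why: Standard silylation of the primary alcohol; the stereocentre (future C6) is untouched and the bulky group directs step 2.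

**Step 2**
Reactants: 2 (S)-5-{[tert-butyl(diphenyl)silyl]oxymethyl}furan-2(5H)-one
Product: 4 (3R,4S,5S)-5-{[tert-butyl(diphenyl)silyl]oxymethyl}-3-[(dimethylamino)methyl]-4-ethenyloxolan-2-one, via bromomagnesium lactone enolate 3 (not isolated)
Conditions: CH2=CHMgBr (1.5 equiv), CuBr·SMe2 (20 mol %), THF, −78 °C; then Me2N=CH2+ I− (2 equiv), −78 °C to rt
Reagents that add atoms: vinylmagnesium bromide (C=C[Mg]Br); N,N-dimethylmethyleneiminium iodide, Eschenmoser's salt (C[N+](C)=C.[I-])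
Why: Copper-catalysed conjugate addition anti to the C5 silyloxymethyl group sets C7, and Mannich trapping of the enolate anti to the new vinyl group installs the masked exocyclic methylene (C11 is planarised in step 16, so its configuration does not matter).

**Step 3**
Reactants: 4 (3R,4S,5S)-5-{[tert-butyl(diphenyl)silyl]oxymethyl}-3-[(dimethylamino)methyl]-4-ethenyloxolan-2-one
Product: 5 (3R,4S,5S)-3-[(dimethylamino)methyl]-4-ethenyl-5-(hydroxymethyl)oxolan-2-one
Conditions: TBAF, AcOH, THF, 0 °C to rt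
Reagents that add atoms: none
Why: Buffered fluoride desilylation; the β-amino lactone and all stereocentres are inert to these conditions.

**Step 4**
Reactants: 5 (3R,4S,5S)-3-[(dimethylamino)methyl]-4-ethenyl-5-(hydroxymethyl)oxolan-2-one
Product: 6 (2S,3S,4R)-4-[(dimethylamino)methyl]-3-ethenyl-5-oxooxolane-2-carbaldehyde
Conditions: DMP, CH2Cl2, 0 °C to rt; used crude
Reagents that add atoms: none
Why: Dess–Martin oxidation is non-basic, so the α-oxygenated aldehyde does not epimerise at C6; the amine sits as its acetate salt.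

**Step 5**
Reactants: 6 (2S,3S,4R)-4-[(dimethylamino)methyl]-3-ethenyl-5-oxooxolane-2-carbaldehyde
Product: 7 (3R,4S,5S)-3-[(dimethylamino)methyl]-4-ethenyl-5-[(1Z)-2-iodoprop-1-en-1-yl]oxolan-2-one
Conditions: EtPPh3+ I−, n-BuLi, THF, 0 °C; I2, −78 °C; NaN(SiMe3)2, −78 to −20 °C; then 6, −78 °C to rt
Reagents that add atoms: ethyltriphenylphosphonium iodide (CC[P+](c1ccccc1)(c1ccccc1)c1ccccc1.[I-]); iodine (II)
Why: Wittig olefination with the α-iodo ylide (Stork–Zhao type) goes through the kinetic cis-oxaphosphetane, placing iodine cis to C6, which is the Z geometry needed for C4=C5.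

**Step 6**
Reactants: 8 2-methyl-2-vinyloxirane (racemic isoprene monoepoxide)
Product: 9 (2S)-2-[(4-methoxyphenyl)methoxy]-2-methylbut-3-en-1-ol
Conditions: 4-MeOC6H4CH2OH, Pd2(dba)3·CHCl3 (1 mol %), (R,R)-DACH-phenyl Trost ligand (3 mol %), Et3B (1 mol %), CH2Cl2, rt
Reagents that add atoms: 4-methoxybenzyl alcohol (COc1ccc(CO)cc1)
Why: Pd-catalysed dynamic kinetic asymmetric allylic etherification: the π-allyl diastereomers interconvert and the boron-bound alkoxide delivers the alcohol to the tertiary terminus, setting the C10 quaternary centre.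

**Step 7**
Reactants: 9 (2S)-2-[(4-methoxyphenyl)methoxy]-2-methylbut-3-en-1-ol
Product: 10 (2S)-2-[(4-methoxyphenyl)methoxy]-2-methylbut-3-enal
Conditions: DMP, CH2Cl2, 0 °C
Reagents that add atoms: none
Why: Dess–Martin oxidation; the aldehyde has no α-hydrogen, so C10 cannot racemise.

**Step 8**
Reactants: 10 (2S)-2-[(4-methoxyphenyl)methoxy]-2-methylbut-3-enal
Product: 11 (3RS,4S)-4-[(4-methoxyphenyl)methoxy]-4-methylhex-5-en-1-yn-3-ol (both carbinol epimers carried on)
Conditions: HC≡CMgBr, THF, −78 to 0 °C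
Reagents that add atoms: ethynylmagnesium bromide (C#C[Mg]Br)
Why: Grignard 1,2-addition; the new carbinol centre is oxidised to the C1 ketone in step 10, so its configuration is irrelevant.

**Step 9**
Reactants: 7 (3R,4S,5S)-3-[(dimethylamino)methyl]-4-ethenyl-5-[(1Z)-2-iodoprop-1-en-1-yl]oxolan-2-one; 11 (3RS,4S)-4-[(4-methoxyphenyl)methoxy]-4-methylhex-5-en-1-yn-3-ol
Product: 12 (3R,4S,5S)-3-[(dimethylamino)methyl]-4-ethenyl-5-{(1Z,5RS,6S)-5-hydroxy-6-[(4-methoxyphenyl)methoxy]-2,6-dimethylocta-1,7-dien-3-yn-1-yl}oxolan-2-one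
Conditions: PdCl2(PPh3)2 (5 mol %), CuI (10 mol %), Et3N, THF, rt
Reagents that add atoms: none
Why: Sonogashira coupling forms C3–C4 with retention of the Z vinyl geometry; lactone, amine and free alcohol are tolerated.

**Step 10**
Reactants: 12 (3R,4S,5S)-3-[(dimethylamino)methyl]-4-ethenyl-5-{(1Z,5RS,6S)-5-hydroxy-6-[(4-methoxyphenyl)methoxy]-2,6-dimethylocta-1,7-dien-3-yn-1-yl}oxolan-2-one
Product: 13 (3R,4S,5S)-3-[(dimethylamino)methyl]-4-ethenyl-5-{(1Z,6S)-6-[(4-methoxyphenyl)methoxy]-2,6-dimethyl-5-oxoocta-1,7-dien-3-yn-1-yl}oxolan-2-one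
Conditions: DMP, CH2Cl2, 0 °C
Reagents that add atoms: none
Why: Dess–Martin oxidation of the propargylic alcohol to the ynone converges both epimers to one compound.

**Step 11**
Reactants: 13 (3R,4S,5S)-3-[(dimethylamino)methyl]-4-ethenyl-5-{(1Z,6S)-6-[(4-methoxyphenyl)methoxy]-2,6-dimethyl-5-oxoocta-1,7-dien-3-yn-1-yl}oxolan-2-one
Product: 15 (3R,4S,5S)-3-[(dimethylamino)methyl]-4-ethenyl-5-{(1Z)-2-[(5S)-5-ethenyl-5-methyl-4-oxo-4,5-dihydrofuran-2-yl]prop-1-en-1-yl}oxolan-2-one, via hydroxy ynone 14 (not isolated)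
Conditions: TFA, anisole, CH2Cl2, 0 °C; evaporate; then Ph3PAuNTf2 (5 mol %), CH2Cl2, rt
Reagents that add atoms: none
Why: Acidolysis of the PMB ether (the adjacent ketone prevents ionisation at C10), then gold-catalysed 5-endo-dig hydroalkoxylation of the α'-hydroxy ynone gives the 3(2H)-furanone; the amine is protected as its trifluoroacetate salt and C10 is not touched.

**Step 12**
Reactants: 15 (3R,4S,5S)-3-[(dimethylamino)methyl]-4-ethenyl-5-{(1Z)-2-[(5S)-5-ethenyl-5-methyl-4-oxo-4,5-dihydrofuran-2-yl]prop-1-en-1-yl}oxolan-2-one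
Product: 16 (4Z,8Z,6S,7S,10S,11R)-13-(dimethylamino)-3,10-epoxy-1-oxo-11,13-dihydrogermacra-2,4,8-trien-12,6-olide
Conditions: second-generation Hoveyda–Grubbs catalyst (10 mol %), (+)-CSA (1.05 equiv), 1,2-dichloroethane (1 mM), 60 °C, Ar sparge
Reagents that add atoms: none
Why: Ring-closing metathesis of the two monosubstituted vinyl groups; the furanone bridge and the Z C4=C5 bond already hold C7 and C10 in one arc so only the Z C8=C9 alkene can form, ethylene loss drives closure of the strained ring, and the ammonium salt keeps the amine off ruthenium.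

**Step 13**
Reactants: 16 (4Z,8Z,6S,7S,10S,11R)-13-(dimethylamino)-3,10-epoxy-1-oxo-11,13-dihydrogermacra-2,4,8-trien-12,6-olide
Product: 17 (4Z,6R,7R,8S,9S,10S,11R)-13-(dimethylamino)-3,10-epoxy-8β,9β-dihydroxy-1-oxo-11,13-dihydrogermacra-2,4-dien-12,6-olide
Conditions: OsO4 (5 mol %), NMO, acetone/H2O, 0 °C to rt
Reagents that add atoms: osmium tetroxide (O=[Os](=O)(=O)=O); N-methylmorpholine N-oxide (C[N+]1([O-])CCOCC1); water (O)
Why: Syn-dihydroxylation of the only non-conjugated alkene; the C1 carbonyl carbon is expected to stand nearly perpendicular to the C8=C9 π-plane on the α face, so osmium should add from the β face and set C8 and C9 together. This rests on a hand conformational model, not a calculation.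

**Step 14**
Reactants: 17 (4Z,6R,7R,8S,9S,10S,11R)-13-(dimethylamino)-3,10-epoxy-8β,9β-dihydroxy-1-oxo-11,13-dihydrogermacra-2,4-dien-12,6-olide
Product: 18 (4Z,6R,7S,8S,9S,10S,11R)-13-(dimethylamino)-3,10-epoxy-9β-hydroxy-8β-(2-methylprop-2-enoyloxy)-1-oxo-11,13-dihydrogermacra-2,4-dien-12,6-olide
Conditions: methacrylic anhydride (1.2 equiv), Et3N, DMAP (10 mol %), CH2Cl2, −40 to −20 °C
Reagents that add atoms: methacrylic anhydride (CC(=C)C(=O)OC(=O)C(C)=C)
Why: Kinetic acylation of the less hindered C8 hydroxyl; the C9 hydroxyl is neopentylic (next to quaternary C10), and the same position is also the thermodynamic one if the acyl group migrates.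

**Step 15**
Reactants: 18 (4Z,6R,7S,8S,9S,10S,11R)-13-(dimethylamino)-3,10-epoxy-9β-hydroxy-8β-(2-methylprop-2-enoyloxy)-1-oxo-11,13-dihydrogermacra-2,4-dien-12,6-olide
Product: 19 (4Z,6R,7S,8S,9S,10S,11R)-9β-acetoxy-13-(dimethylamino)-3,10-epoxy-8β-(2-methylprop-2-enoyloxy)-1-oxo-11,13-dihydrogermacra-2,4-dien-12,6-olide
Conditions: Ac2O, DMAP, pyridine, CH2Cl2, 0 °C to rt
Reagents that add atoms: acetic anhydride (CC(=O)OC(C)=O)
Why: DMAP-catalysed acetylation of the remaining hindered secondary alcohol; no stereocentre changes.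

**Step 16**
Reactants: 19 (4Z,6R,7S,8S,9S,10S,11R)-9β-acetoxy-13-(dimethylamino)-3,10-epoxy-8β-(2-methylprop-2-enoyloxy)-1-oxo-11,13-dihydrogermacra-2,4-dien-12,6-olide
Product: 21 (4Z,6R,7S,8S,9S,10S)-9-acetoxy-3,10-epoxy-8-(2-methylprop-2-enoyloxy)-1-oxogermacra-2,4,11(13)-trien-12,6-olide (CNP0365569.2), via trimethylammonium iodide 20 (not isolated)
Conditions: MeI, acetone, rt; then NaHCO3, H2O/EtOAc, rt
Reagents that add atoms: none
Why: N-Quaternisation followed by mild-base E1cB (Hofmann-type) elimination of trimethylamine unveils the α-methylene lactone without touching the two esters or the furanone.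

**Compound list**
1 | (S)-5-(hydroxymethyl)furan-2(5H)-one | OC[C@H]1OC(=O)C=C1 | starting material
2 | (S)-5-{[tert-butyl(diphenyl)silyl]oxymethyl}furan-2(5H)-one | CC(C)(C)[Si](OC[C@H]1OC(=O)C=C1)(c2ccccc2)c3ccccc3 | intermediate
3 | bromomagnesium enolate of (4S,5S)-5-{[tert-butyl(diphenyl)silyl]oxymethyl}-4-ethenyloxolan-2-one | C=C[C@H]1C=C(O[Mg]Br)O[C@@H]1CO[Si](c2ccccc2)(c3ccccc3)C(C)(C)C | intermediate
4 | (3R,4S,5S)-5-{[tert-butyl(diphenyl)silyl]oxymethyl}-3-[(dimethylamino)methyl]-4-ethenyloxolan-2-one | C=C[C@H]1[C@H](CN(C)C)C(=O)O[C@@H]1CO[Si](c2ccccc2)(c3ccccc3)C(C)(C)C | intermediate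
5 | (3R,4S,5S)-3-[(dimethylamino)methyl]-4-ethenyl-5-(hydroxymethyl)oxolan-2-one | C=C[C@H]1[C@H](CN(C)C)C(=O)O[C@@H]1CO | intermediate
6 | (2S,3S,4R)-4-[(dimethylamino)methyl]-3-ethenyl-5-oxooxolane-2-carbaldehyde | C=C[C@H]1[C@H](CN(C)C)C(=O)O[C@@H]1C=O | intermediate
7 | (3R,4S,5S)-3-[(dimethylamino)methyl]-4-ethenyl-5-[(1Z)-2-iodoprop-1-en-1-yl]oxolan-2-one | C=C[C@H]1[C@H](CN(C)C)C(=O)O[C@@H]1/C=C(/C)I | intermediate
8 | 2-methyl-2-vinyloxirane (racemic) | CC1(C=C)CO1 | starting material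
9 | (2S)-2-[(4-methoxyphenyl)methoxy]-2-methylbut-3-en-1-ol | OC[C@@](C)(OCc1ccc(OC)cc1)C=C | intermediate
10 | (2S)-2-[(4-methoxyphenyl)methoxy]-2-methylbut-3-enal | O=C[C@@](C)(OCc1ccc(OC)cc1)C=C | intermediate
11 | (3RS,4S)-4-[(4-methoxyphenyl)methoxy]-4-methylhex-5-en-1-yn-3-ol | C#CC(O)[C@@](C)(OCc1ccc(OC)cc1)C=C | intermediate
12 | (3R,4S,5S)-3-[(dimethylamino)methyl]-4-ethenyl-5-{(1Z,5RS,6S)-5-hydroxy-6-[(4-methoxyphenyl)methoxy]-2,6-dimethylocta-1,7-dien-3-yn-1-yl}oxolan-2-one | C=C[C@H]1[C@H](CN(C)C)C(=O)O[C@@H]1/C=C(/C)C#CC(O)[C@@](C)(OCc2ccc(OC)cc2)C=C | intermediate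
13 | (3R,4S,5S)-3-[(dimethylamino)methyl]-4-ethenyl-5-{(1Z,6S)-6-[(4-methoxyphenyl)methoxy]-2,6-dimethyl-5-oxoocta-1,7-dien-3-yn-1-yl}oxolan-2-one | C=C[C@H]1[C@H](CN(C)C)C(=O)O[C@@H]1/C=C(/C)C#CC(=O)[C@@](C)(OCc2ccc(OC)cc2)C=C | intermediate
14 | (3R,4S,5S)-3-[(dimethylamino)methyl]-4-ethenyl-5-[(1Z,6S)-6-hydroxy-2,6-dimethyl-5-oxoocta-1,7-dien-3-yn-1-yl]oxolan-2-one | C=C[C@H]1[C@H](CN(C)C)C(=O)O[C@@H]1/C=C(/C)C#CC(=O)[C@@](C)(O)C=C | intermediate
15 | (3R,4S,5S)-3-[(dimethylamino)methyl]-4-ethenyl-5-{(1Z)-2-[(5S)-5-ethenyl-5-methyl-4-oxo-4,5-dihydrofuran-2-yl]prop-1-en-1-yl}oxolan-2-one | C=C[C@H]1[C@H](CN(C)C)C(=O)O[C@@H]1/C=C(/C)C2=CC(=O)[C@@](C)(O2)C=C | intermediate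
16 | (4Z,8Z,6S,7S,10S,11R)-13-(dimethylamino)-3,10-epoxy-1-oxo-11,13-dihydrogermacra-2,4,8-trien-12,6-olide | CN(C)C[C@@H]1C(=O)O[C@@H]2/C=C(/C)C3=CC(=O)[C@@](C)(O3)/C=C\[C@@H]12 | intermediate
17 | (4Z,6R,7R,8S,9S,10S,11R)-13-(dimethylamino)-3,10-epoxy-8β,9β-dihydroxy-1-oxo-11,13-dihydrogermacra-2,4-dien-12,6-olide | CN(C)C[C@@H]1C(=O)O[C@@H]2/C=C(/C)C3=CC(=O)[C@@](C)(O3)[C@@H](O)[C@@H](O)[C@@H]12 | intermediate
18 | (4Z,6R,7S,8S,9S,10S,11R)-13-(dimethylamino)-3,10-epoxy-9β-hydroxy-8β-(2-methylprop-2-enoyloxy)-1-oxo-11,13-dihydrogermacra-2,4-dien-12,6-olide | CN(C)C[C@@H]1C(=O)O[C@@H]2/C=C(/C)C3=CC(=O)[C@@](C)(O3)[C@@H](O)[C@@H](OC(=O)C(C)=C)[C@@H]12 | intermediate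
19 | (4Z,6R,7S,8S,9S,10S,11R)-9β-acetoxy-13-(dimethylamino)-3,10-epoxy-8β-(2-methylprop-2-enoyloxy)-1-oxo-11,13-dihydrogermacra-2,4-dien-12,6-olide | CN(C)C[C@@H]1C(=O)O[C@@H]2/C=C(/C)C3=CC(=O)[C@@](C)(O3)[C@@H](OC(C)=O)[C@@H](OC(=O)C(C)=C)[C@@H]12 | intermediate
20 | N,N,N-trimethylammonium iodide of 19 (13-trimethylammonio compound) | C[N+](C)(C)C[C@@H]1C(=O)O[C@@H]2/C=C(/C)C3=CC(=O)[C@@](C)(O3)[C@@H](OC(C)=O)[C@@H](OC(=O)C(C)=C)[C@@H]12.[I-] | intermediate
21 | (4Z,6R,7S,8S,9S,10S)-9-acetoxy-3,10-epoxy-8-(2-methylprop-2-enoyloxy)-1-oxogermacra-2,4,11(13)-trien-12,6-olide (CNP0365569.2) | C=C(C)C(=O)O[C@H]1[C@H]2C(=C)C(=O)O[C@@H]2/C=C(/C)C2=CC(=O)[C@@](C)(O2)[C@H]1OC(C)=O | target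

**Totals**
Total step count: 16. Longest linear sequence: 13 steps (steps 1–5, then 9–16); the alkyne branch is 3 steps (6–8).

**Three steps most likely to fail, each with a fallback**

Step 12 (RCM to the bridged, strained Z,Z-triene). The ring may not close against the strain of the ether-bridged bicycle, giving dimers instead. The fallback closes the ten-membered carbocycle before the bridge exists. It sets out from 13: diethylamine in ethanol adds to the ynone to give the E-configured diethylamino enone F1. Ring-closing metathesis of F1 (same ruthenium catalyst, ammonium salt) then closes an unbridged, more flexible ring, the macrocyclic enaminone F2. TFA/anisole removes the PMB group, and the freed C10 hydroxyl displaces diethylamine at C3 across the ring (acid-mediated addition–elimination, the classical enaminone-to-furanone closure). This returns to the route at 16.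

Step 13 (face and site selectivity of the osmylation). If osmium adds to the α face instead, the fallback uses the same facial bias to deliver hydride rather than oxygen. It sets out from 16: osmylation as in step 13 gives the 8α,9α-diol F3; Swern oxidation gives the 8,9-diketone F4 (kept cold, since H7 is now enolisable). Reduction with NaBH4/CeCl3·7H2O in MeOH at −78 °C brings hydride in from the open α face and pushes both hydroxyls to the β face. This returns to the route at 17. It does not help if osmium attacks a different alkene.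

Step 14 (differentiating the two secondary hydroxyls). If direct acylation gives mixtures, the fallback reverses the order and takes regiocontrol from orthoester opening. It sets out from 17: MeC(OMe)3 with PPTS gives the cyclic 8,9-orthoacetate F5. Brief hydrolysis with aqueous AcOH opens it with the acetate on the more hindered oxygen, giving the 9-acetate 8-alcohol F6. Methacrylic anhydride/DMAP then acylates the free C8 hydroxyl. This returns to the route at 19, skipping 18.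

**Further compounds**
F1 | step 12 | (3R,4S,5S)-5-{(1Z,3E,6S)-3-(diethylamino)-6-[(4-methoxyphenyl)methoxy]-2,6-dimethyl-5-oxoocta-1,3,7-trien-1-yl}-3-[(dimethylamino)methyl]-4-ethenyloxolan-2-one | C=C[C@H]1[C@H](CN(C)C)C(=O)O[C@@H]1/C=C(/C)\C(N(CC)CC)=C/C(=O)[C@@](C)(OCc2ccc(OC)cc2)C=C
F2 | step 12 | (2E,4Z,8Z)-3-(diethylamino)-13-(dimethylamino)-10-[(4-methoxyphenyl)methoxy]-1-oxo-11,13-dihydrogermacra-2,4,8-trien-12,6-olide (no ether bridge; configuration as in 16) | CN(C)C[C@@H]1C(=O)O[C@@H]2/C=C(/C)\C(N(CC)CC)=C/C(=O)[C@@](C)(OCc3ccc(OC)cc3)/C=C\[C@@H]12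
F3 | step 13 | (4Z,6R,7R,8R,9R,10S,11R)-13-(dimethylamino)-3,10-epoxy-8α,9α-dihydroxy-1-oxo-11,13-dihydrogermacra-2,4-dien-12,6-olide (8,9-di-epi-17) | CN(C)C[C@@H]1C(=O)O[C@@H]2/C=C(/C)C3=CC(=O)[C@@](C)(O3)[C@H](O)[C@H](O)[C@@H]12
F4 | step 13 | (4Z)-13-(dimethylamino)-3,10-epoxy-1,8,9-trioxo-11,13-dihydrogermacra-2,4-dien-12,6-olide (configuration at C6, C7, C10, C11 as in 16) | CN(C)C[C@@H]1C(=O)O[C@@H]2/C=C(/C)C3=CC(=O)[C@@](C)(O3)C(=O)C(=O)[C@@H]12
F5 | step 14 | 8β,9β-O-(1-methoxyethylidene) cyclic orthoacetate of 17 (orthoester carbon: both epimers) | CN(C)C[C@@H]1C(=O)O[C@@H]2/C=C(/C)C3=CC(=O)[C@@](C)(O3)[C@H]4OC(C)(OC)O[C@H]4[C@@H]12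
F6 | step 14 | (4Z,6R,7R,8S,9S,10S,11R)-9β-acetoxy-13-(dimethylamino)-3,10-epoxy-8β-hydroxy-1-oxo-11,13-dihydrogermacra-2,4-dien-12,6-olide | CN(C)C[C@@H]1C(=O)O[C@@H]2/C=C(/C)C3=CC(=O)[C@@](C)(O3)[C@@H](OC(C)=O)[C@@H](O)[C@@H]12
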